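**Plan**
- Feature used: with the rings lettered A to G from the 2,4,6-trihydroxyphenyl end, ring D carries oxygen on C1, C3 and C5 (a phloroglucinol pattern), and its C4, between the C3 and C5 hydroxyls, holds the oxygen of ring E. Unfolded, this is a six-carbon 3,5-dioxo ester with an aryloxy group on C6.
- Cuts, in retrosynthetic order: all sixteen O–CH3 bonds; the aryl C–O bonds on the oxygen-flanked carbons of rings A, B and C (each partner a halobenzaldehyde whose CHO later becomes OH); the C4–C3 bond of ring D; the C4–C5 bond of the hexanoate chain and the ArO–CH2 bond; the ring F C1–O and ring G C1–O bonds.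
- Forward: rings G and F are joined, ring E (from a salicylaldehyde) is coupled to them, its freed oxygen is alkylated and the chain is grown to the triketide. The Claisen step closes ring D, the only ring built; the other six are bought as benzene derivatives. Rings C, B and A are then added one at a time by arylation/Baeyer–Villiger cycles, and all methyl ethers are cleaved at the end.
- Stereochemistry: none arises; the target has no stereocentre and no configurationally stable axis.

Key step: step 8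

Remark: methyl ethers are the only permanent protecting groups; 4-fluoro-3,5-dimethoxybenzaldehyde is taken as a purchasable building block, like the other starting materials.

Abbreviations in names: ArE = 3,5-dimethoxy-2-[3,5-dimethoxy-4-(3,4,5-trimethoxyphenoxy)phenoxy]phenyl (rings E, F, G); ArC = 2-[4-(ArE–O)-3,5-dimethoxyphenoxy]-3,4,5-trimethoxyphenyl (rings C to G).

**Step 1**
Reactants: 1 2-hydroxy-4,6-dimethoxybenzaldehyde
Product: 2 2-(benzyloxy)-4,6-dimethoxybenzaldehyde
Conditions: BnBr, K2CO3, DMF, 60 °C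
Reagents that add atoms: benzyl bromide, BrCc1ccccc1
Why: Williamson etherification of the chelated phenol masks the oxygen that will later become the D–E ether oxygen as a benzyl ether, which survives peracid and copper catalysis.

**Step 2**
Reactants: 2 2-(benzyloxy)-4,6-dimethoxybenzaldehyde
Product: 4 2-(benzyloxy)-4,6-dimethoxyphenol, via aryl formate 3 (not isolated)
Conditions: mCPBA, CH2Cl2, 0 °C to rt; then K2CO3 (cat.), MeOH, rt
Reagents that add atoms: 3-chloroperbenzoic acid (mCPBA), OOC(=O)c1cccc(Cl)c1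
Why: Baeyer–Villiger oxidation of a 2,4,6-trialkoxybenzaldehyde proceeds by aryl migration to the formate, and methanolysis frees the phenol that sits between the benzyloxy and a methoxy group.

**Step 3**
Reactants: 5 4-bromo-2,6-dimethoxyphenol; 6 (3,4,5-trimethoxyphenyl)boronic acid
Product: 7 5-bromo-1,3-dimethoxy-2-(3,4,5-trimethoxyphenoxy)benzene
Conditions: Cu(OAc)2 (2 equiv), pyridine, 4 Å molecular sieves, CH2Cl2, air, rt
Reagents that add atoms: none
Why: Chan–Lam coupling arylates doubly ortho-substituted phenols at room temperature and leaves the aryl bromide untouched, so rings F and G should be joined without self-condensation of 5.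

**Step 4**
Reactants: 4 2-(benzyloxy)-4,6-dimethoxyphenol; 7 5-bromo-1,3-dimethoxy-2-(3,4,5-trimethoxyphenoxy)benzene
Product: 8 1-(benzyloxy)-3,5-dimethoxy-2-[3,5-dimethoxy-4-(3,4,5-trimethoxyphenoxy)phenoxy]benzene
Conditions: CuI (10 mol %), picolinic acid (20 mol %), K3PO4, DMSO, 90 °C, argon
Reagents that add atoms: none
Why: Ullmann ether synthesis between a hindered, electron-rich phenol and an aryl bromide with two free ortho positions is the favourable polarity for the E–O–F bond.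

**Step 5**
Reactants: 8 1-(benzyloxy)-3,5-dimethoxy-2-[3,5-dimethoxy-4-(3,4,5-trimethoxyphenoxy)phenoxy]benzene
Product: 9 3,5-dimethoxy-2-[3,5-dimethoxy-4-(3,4,5-trimethoxyphenoxy)phenoxy]phenol (ArE–OH)
Conditions: H2 (1 atm), Pd/C, EtOAc–MeOH, rt
Reagents that add atoms: none
Why: Hydrogenolysis of the single benzyl ether should free the ring E hydroxyl while aryl methyl ethers and diaryl ethers stay intact.

**Step 6**
Reactants: 9 ArE–OH; 10 methyl bromoacetate
Product: 11 methyl 2-(ArE–O)acetate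
Conditions: K2CO3, acetone, reflux
Reagents that add atoms: none
Why: Williamson alkylation (SN2 at the sp3 carbon of the bromo ester) places the future D–E oxygen on carbon without any hindered aryl–oxygen bond formation.

**Step 7**
Reactants: 11 methyl 2-(ArE–O)acetate; 12 methyl acetoacetate
Product: 13 methyl 6-(ArE–O)-3,5-dioxohexanoate
Conditions: 12 (2.2 equiv), LiN(iPr)2 (4.4 equiv), THF, 0 °C; then 11, −78 to 0 °C; aqueous HCl
Reagents that add atoms: none
Why: Claisen condensation of the acetoacetate dianion through its terminal carbon with an ester is the standard entry to 3,5-dioxo esters, and the excess of dianion compensates for the acidic product and the enolisable aryloxyacetate.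

**Step 8**
Reactants: 13 methyl 6-(ArE–O)-3,5-dioxohexanoate
Product: 14 2-(ArE–O)benzene-1,3,5-triol
Conditions: LiN(iPr)2 (4 equiv), THF, −78 °C to rt, argon; aqueous HCl
Reagents that add atoms: none
Why: LiN(iPr)2 first removes one proton from each doubly activated methylene (C2, C4) and then the C6 proton, which is acidified by the C5 carbonyl and the aryloxy oxygen; the C6 carbanion of the trianion adds to the ester carbonyl C1 and methoxide leaves, so that the new C6–C1 bond is the C4–C3 bond of ring D. The ring enolate formed in this way is the phloroglucinolate itself, and acid work-up should give the triol without a separate aromatisation step. The closest known reaction type is the biomimetic intramolecular Claisen (Dieckmann-type) cyclisation of 3,5-dioxo ester polyanions to phloroglucinols. Ring D closes in the 6-(enolendo)-exo-trig mode, and no stereocentre is formed. The step needs C-acylation to win over O-acylation through the C5 enolate oxygen (2-pyranone formation); this is secured by complete trianion formation in aprotic THF, where the terminal carbanion is the strongest nucleophile and the aryloxy group allows the third deprotonation at low temperature. The hindered D–E oxygen is already in place from step 6, and the three hydroxyls emerge differentiated as one para and two ortho to the aryloxy group.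

**Step 9**
Reactants: 14 2-(ArE–O)benzene-1,3,5-triol; 15 2-bromo-3,4,5-trimethoxybenzaldehyde
Product: 16 2-[4-(ArE–O)-3,5-dihydroxyphenoxy]-3,4,5-trimethoxybenzaldehyde
Conditions: 15 (1.0 equiv), CuI (10 mol %), picolinic acid (20 mol %), K3PO4, DMSO, 80 °C, argon
Reagents that add atoms: none
Why: In this Ullmann ether synthesis, assisted by the ortho formyl group, the para hydroxyl of ring D (two ortho hydrogens) should couple in preference to the two hydroxyls next to the aryloxy group, because the bromine-bearing carbon is itself flanked by CHO and OMe and a tri-ortho-substituted ether would have to form at the other sites.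

**Step 10**
Reactants: 16 2-[4-(ArE–O)-3,5-dihydroxyphenoxy]-3,4,5-trimethoxybenzaldehyde
Product: 17 2-[4-(ArE–O)-3,5-dimethoxyphenoxy]-3,4,5-trimethoxybenzaldehyde (ArC–CHO)
Conditions: MeI, K2CO3, DMF, rt
Reagents that add atoms: iodomethane, CI
Why: Williamson methylation of the two remaining ring D hydroxyls removes competing nucleophiles before the next arylations, and the aldehyde is inert to these conditions.

**Step 11**
Reactants: 17 ArC–CHO
Product: 19 2-[4-(ArE–O)-3,5-dimethoxyphenoxy]-3,4,5-trimethoxyphenol (ArC–OH), via aryl formate 18 (not isolated)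
Conditions: mCPBA, CH2Cl2, 0 °C to rt; then K2CO3 (cat.), MeOH, rt
Reagents that add atoms: 3-chloroperbenzoic acid (mCPBA), OOC(=O)c1cccc(Cl)c1
Why: Baeyer–Villiger oxidation of a benzaldehyde with ortho-aryloxy and para-methoxy donors gives the formate by aryl migration, and methanolysis reveals the ring C hydroxyl on the carbon that must carry ring B.

**Step 12**
Reactants: 19 ArC–OH; 20 4-fluoro-3,5-dimethoxybenzaldehyde
Product: 21 4-(ArC–O)-3,5-dimethoxybenzaldehyde
Conditions: Cs2CO3, DMSO, 120 °C, argon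
Reagents that add atoms: none
Why: Nucleophilic aromatic substitution (addition–elimination) of fluoride para to the formyl group should tolerate the two flanking methoxy groups better than a metal-catalysed coupling, since the phenoxide attacks the small C–F carbon from above the ring plane.

**Step 13**
Reactants: 21 4-(ArC–O)-3,5-dimethoxybenzaldehyde
Product: 23 4-(ArC–O)-3,5-dimethoxyphenol, via aryl formate 22 (not isolated)
Conditions: mCPBA, CH2Cl2, 0 °C to rt; then K2CO3 (cat.), MeOH, rt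
Reagents that add atoms: 3-chloroperbenzoic acid (mCPBA), OOC(=O)c1cccc(Cl)c1
Why: Baeyer–Villiger oxidation of a 4-aryloxy-3,5-dimethoxybenzaldehyde should follow the behaviour of 3,4,5-trimethoxybenzaldehyde, aryl migration giving the formate and then the ring B phenol.

**Step 14**
Reactants: 23 4-(ArC–O)-3,5-dimethoxyphenol; 20 4-fluoro-3,5-dimethoxybenzaldehyde
Product: 24 4-[4-(ArC–O)-3,5-dimethoxyphenoxy]-3,5-dimethoxybenzaldehyde
Conditions: K2CO3, DMF, 110 °C, argon
Reagents that add atoms: none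
Why: The unhindered ring B phenoxide should displace the para-activated fluoride by nucleophilic aromatic substitution more readily than in step 12, since only the electrophile is ortho-disubstituted.

**Step 15**
Reactants: 24 4-[4-(ArC–O)-3,5-dimethoxyphenoxy]-3,5-dimethoxybenzaldehyde
Product: 26 4-[4-(ArC–O)-3,5-dimethoxyphenoxy]-3,5-dimethoxyphenol, via aryl formate 25 (not isolated)
Conditions: mCPBA, CH2Cl2, 0 °C to rt; then K2CO3 (cat.), MeOH, rt
Reagents that add atoms: 3-chloroperbenzoic acid (mCPBA), OOC(=O)c1cccc(Cl)c1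
Why: Baeyer–Villiger oxidation and methanolysis turn the formyl group into the para hydroxyl of ring A, which needs no protection because the next step unmasks all hydroxyls.

**Step 16**
Reactants: 26 4-[4-(ArC–O)-3,5-dimethoxyphenoxy]-3,5-dimethoxyphenol
Product: 27 CNP0351377.0, 2-{4-[2-(4-{2-[4-(3,4,5-trihydroxyphenoxy)-3,5-dihydroxyphenoxy]-3,5-dihydroxyphenoxy}-3,5-dihydroxyphenoxy)-3,4,5-trihydroxyphenoxy]-3,5-dihydroxyphenoxy}benzene-1,3,5-triol
Conditions: BBr3 (excess), CH2Cl2, −78 °C to rt, argon; then H2O, 0 °C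
Reagents that add atoms: none
Why: BBr3 cleaves aryl methyl ethers by O–CH3 scission through aryloxyboron bromides while diaryl ether bonds are untouched, so the sixteen methoxy groups should fall in one operation to the heptadecaol, which is to be handled under argon.

**Compound list**
1 | 2-hydroxy-4,6-dimethoxybenzaldehyde | COc1cc(O)c(C=O)c(OC)c1 | starting material
2 | 2-(benzyloxy)-4,6-dimethoxybenzaldehyde | COc1cc(OCc2ccccc2)c(C=O)c(OC)c1 | intermediate
3 | 2-(benzyloxy)-4,6-dimethoxyphenyl formate | COc1cc(OCc2ccccc2)c(OC=O)c(OC)c1 | intermediate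
4 | 2-(benzyloxy)-4,6-dimethoxyphenol | COc1cc(OCc2ccccc2)c(O)c(OC)c1 | intermediate
5 | 4-bromo-2,6-dimethoxyphenol | COc1cc(Br)cc(OC)c1O | starting material
6 | (3,4,5-trimethoxyphenyl)boronic acid | COc1cc(B(O)O)cc(OC)c1OC | starting material
7 | 5-bromo-1,3-dimethoxy-2-(3,4,5-trimethoxyphenoxy)benzene | COc1cc(Br)cc(OC)c1Oc1cc(OC)c(OC)c(OC)c1 | intermediate
8 | 1-(benzyloxy)-3,5-dimethoxy-2-[3,5-dimethoxy-4-(3,4,5-trimethoxyphenoxy)phenoxy]benzene | COc1cc(OCc2ccccc2)c(Oc2cc(OC)c(Oc3cc(OC)c(OC)c(OC)c3)c(OC)c2)c(OC)c1 | intermediate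
9 | 3,5-dimethoxy-2-[3,5-dimethoxy-4-(3,4,5-trimethoxyphenoxy)phenoxy]phenol (ArE–OH) | COc1cc(O)c(Oc2cc(OC)c(Oc3cc(OC)c(OC)c(OC)c3)c(OC)c2)c(OC)c1 | intermediate
10 | methyl bromoacetate | COC(=O)CBr | starting material
11 | methyl 2-(ArE–O)acetate | COC(=O)COc1cc(OC)cc(OC)c1Oc1cc(OC)c(Oc2cc(OC)c(OC)c(OC)c2)c(OC)c1 | intermediate
12 | methyl acetoacetate | COC(=O)CC(C)=O | starting material
13 | methyl 6-(ArE–O)-3,5-dioxohexanoate | COC(=O)CC(=O)CC(=O)COc1cc(OC)cc(OC)c1Oc1cc(OC)c(Oc2cc(OC)c(OC)c(OC)c2)c(OC)c1 | intermediate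
14 | 2-(ArE–O)benzene-1,3,5-triol | Oc1cc(O)c(Oc2cc(OC)cc(OC)c2Oc2cc(OC)c(Oc3cc(OC)c(OC)c(OC)c3)c(OC)c2)c(O)c1 | intermediate
15 | 2-bromo-3,4,5-trimethoxybenzaldehyde | COc1cc(C=O)c(Br)c(OC)c1OC | starting material
16 | 2-[4-(ArE–O)-3,5-dihydroxyphenoxy]-3,4,5-trimethoxybenzaldehyde | O=Cc1cc(OC)c(OC)c(OC)c1Oc1cc(O)c(Oc2cc(OC)cc(OC)c2Oc2cc(OC)c(Oc3cc(OC)c(OC)c(OC)c3)c(OC)c2)c(O)c1 | intermediate
17 | 2-[4-(ArE–O)-3,5-dimethoxyphenoxy]-3,4,5-trimethoxybenzaldehyde (ArC–CHO) | O=Cc1cc(OC)c(OC)c(OC)c1Oc1cc(OC)c(Oc2cc(OC)cc(OC)c2Oc2cc(OC)c(Oc3cc(OC)c(OC)c(OC)c3)c(OC)c2)c(OC)c1 | intermediate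
18 | 2-[4-(ArE–O)-3,5-dimethoxyphenoxy]-3,4,5-trimethoxyphenyl formate | O=COc1cc(OC)c(OC)c(OC)c1Oc1cc(OC)c(Oc2cc(OC)cc(OC)c2Oc2cc(OC)c(Oc3cc(OC)c(OC)c(OC)c3)c(OC)c2)c(OC)c1 | intermediate
19 | 2-[4-(ArE–O)-3,5-dimethoxyphenoxy]-3,4,5-trimethoxyphenol (ArC–OH) | Oc1cc(OC)c(OC)c(OC)c1Oc1cc(OC)c(Oc2cc(OC)cc(OC)c2Oc2cc(OC)c(Oc3cc(OC)c(OC)c(OC)c3)c(OC)c2)c(OC)c1 | intermediate
20 | 4-fluoro-3,5-dimethoxybenzaldehyde | COc1cc(C=O)cc(OC)c1F | starting material
21 | 4-(ArC–O)-3,5-dimethoxybenzaldehyde | O=Cc1cc(OC)c(Oc2cc(OC)c(OC)c(OC)c2Oc2cc(OC)c(Oc3cc(OC)cc(OC)c3Oc3cc(OC)c(Oc4cc(OC)c(OC)c(OC)c4)c(OC)c3)c(OC)c2)c(OC)c1 | intermediate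
22 | 4-(ArC–O)-3,5-dimethoxyphenyl formate | O=COc1cc(OC)c(Oc2cc(OC)c(OC)c(OC)c2Oc2cc(OC)c(Oc3cc(OC)cc(OC)c3Oc3cc(OC)c(Oc4cc(OC)c(OC)c(OC)c4)c(OC)c3)c(OC)c2)c(OC)c1 | intermediate
23 | 4-(ArC–O)-3,5-dimethoxyphenol | Oc1cc(OC)c(Oc2cc(OC)c(OC)c(OC)c2Oc2cc(OC)c(Oc3cc(OC)cc(OC)c3Oc3cc(OC)c(Oc4cc(OC)c(OC)c(OC)c4)c(OC)c3)c(OC)c2)c(OC)c1 | intermediate
24 | 4-[4-(ArC–O)-3,5-dimethoxyphenoxy]-3,5-dimethoxybenzaldehyde | O=Cc1cc(OC)c(Oc2cc(OC)c(Oc3cc(OC)c(OC)c(OC)c3Oc3cc(OC)c(Oc4cc(OC)cc(OC)c4Oc4cc(OC)c(Oc5cc(OC)c(OC)c(OC)c5)c(OC)c4)c(OC)c3)c(OC)c2)c(OC)c1 | intermediate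
25 | 4-[4-(ArC–O)-3,5-dimethoxyphenoxy]-3,5-dimethoxyphenyl formate | O=COc1cc(OC)c(Oc2cc(OC)c(Oc3cc(OC)c(OC)c(OC)c3Oc3cc(OC)c(Oc4cc(OC)cc(OC)c4Oc4cc(OC)c(Oc5cc(OC)c(OC)c(OC)c5)c(OC)c4)c(OC)c3)c(OC)c2)c(OC)c1 | intermediate
26 | 4-[4-(ArC–O)-3,5-dimethoxyphenoxy]-3,5-dimethoxyphenol | Oc1cc(OC)c(Oc2cc(OC)c(Oc3cc(OC)c(OC)c(OC)c3Oc3cc(OC)c(Oc4cc(OC)cc(OC)c4Oc4cc(OC)c(Oc5cc(OC)c(OC)c(OC)c5)c(OC)c4)c(OC)c3)c(OC)c2)c(OC)c1 | intermediate
27 | CNP0351377.0 (heptadecahydroxy heptaphenyl hexaether, name as in step 16) | Oc1cc(O)c(Oc2cc(O)c(Oc3cc(O)c(O)c(O)c3Oc3cc(O)c(Oc4cc(O)cc(O)c4Oc4cc(O)c(Oc5cc(O)c(O)c(O)c5)c(O)c4)c(O)c3)c(O)c2)c(O)c1 | target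

**Totals**
Total step count: 16.
Longest linear sequence: 15 steps (from 1 through steps 1, 2 and 4 to 16; step 3 is a side branch).

**Steps most likely to fail**

Step 8. The ring may close through the C5 enolate oxygen (lactonisation to a 2-pyranone), or the third deprotonation may stay incomplete so that the chain is only enolised and recovered or degraded. Fallback: ring D would then be taken from an aromatic building block. Setting out from phenol 9, nucleophilic aromatic substitution on fluoro aldehyde 20 (Cs2CO3, DMSO, 120 °C) would give 4-(ArE–O)-3,5-dimethoxybenzaldehyde F1. Baeyer–Villiger oxidation (mCPBA, CH2Cl2; then K2CO3, MeOH) would pass through 4-(ArE–O)-3,5-dimethoxyphenyl formate F2 to 4-(ArE–O)-3,5-dimethoxyphenol F3. Ullmann coupling of F3 with bromo aldehyde 15 (CuI, picolinic acid, K3PO4, DMSO, 90 °C) would come back to the route at 17.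

Step 9. Arylation may occur at a hydroxyl next to the aryloxy group or at two hydroxyls, and the electron-rich ring D carbons of the polyphenolate may condense with the formyl group. Fallback: the para oxygen would be singled out by a bulky temporary group before any aldehyde is present. Setting out from triol 14, iPr3SiCl and imidazole (DMF, 0 °C) should silylate the least hindered hydroxyl to give 2-(ArE–O)-5-[(triisopropylsilyl)oxy]benzene-1,3-diol F4. Methylation (MeI, K2CO3, acetone) would give [4-(ArE–O)-3,5-dimethoxyphenoxy]tri(propan-2-yl)silane F5. Desilylation (Bu4NF, AcOH, THF) would release 4-(ArE–O)-3,5-dimethoxyphenol F3, the same phenol as in the fallback for step 8. Its Ullmann coupling with 15 would come back to the route at 17.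

Step 12. Addition of the ortho-substituted phenoxide to the fluorine-bearing carbon between two methoxy groups may be too slow, so that degradation of the aldehyde at the temperature required takes over. Fallback: ring B would be grown on the ring C oxygen by the same polyketide folding that builds ring D. Setting out from phenol 19, alkylation with 10 (K2CO3, acetone) would give methyl 2-(ArC–O)acetate F6. Acylation of the dianion of 12 (LiN(iPr)2, THF) would give methyl 6-(ArC–O)-3,5-dioxohexanoate F7, and Claisen cyclisation (LiN(iPr)2, THF; aqueous HCl) would give 2-(ArC–O)benzene-1,3,5-triol F8. Substitution of the fluoride of 20 by the para hydroxyl (K2CO3, DMF, 90 °C) would give 4-[4-(ArC–O)-3,5-dihydroxyphenoxy]-3,5-dimethoxybenzaldehyde F9. Methylation (MeI, K2CO3, DMF) would come back to the route at 24.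

**Further compounds**
F1 | step 8 | 4-(ArE–O)-3,5-dimethoxybenzaldehyde | O=Cc1cc(OC)c(Oc2cc(OC)cc(OC)c2Oc2cc(OC)c(Oc3cc(OC)c(OC)c(OC)c3)c(OC)c2)c(OC)c1
F2 | step 8 | 4-(ArE–O)-3,5-dimethoxyphenyl formate | O=COc1cc(OC)c(Oc2cc(OC)cc(OC)c2Oc2cc(OC)c(Oc3cc(OC)c(OC)c(OC)c3)c(OC)c2)c(OC)c1
F3 | step 8 | 4-(ArE–O)-3,5-dimethoxyphenol | Oc1cc(OC)c(Oc2cc(OC)cc(OC)c2Oc2cc(OC)c(Oc3cc(OC)c(OC)c(OC)c3)c(OC)c2)c(OC)c1
F4 | step 9 | 2-(ArE–O)-5-[(triisopropylsilyl)oxy]benzene-1,3-diol | CC(C)[Si](Oc1cc(O)c(Oc2cc(OC)cc(OC)c2Oc2cc(OC)c(Oc3cc(OC)c(OC)c(OC)c3)c(OC)c2)c(O)c1)(C(C)C)C(C)C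
F5 | step 9 | [4-(ArE–O)-3,5-dimethoxyphenoxy]tri(propan-2-yl)silane | CC(C)[Si](Oc1cc(OC)c(Oc2cc(OC)cc(OC)c2Oc2cc(OC)c(Oc3cc(OC)c(OC)c(OC)c3)c(OC)c2)c(OC)c1)(C(C)C)C(C)C
F6 | step 12 | methyl 2-(ArC–O)acetate | COC(=O)COc1cc(OC)c(OC)c(OC)c1Oc1cc(OC)c(Oc2cc(OC)cc(OC)c2Oc2cc(OC)c(Oc3cc(OC)c(OC)c(OC)c3)c(OC)c2)c(OC)c1
F7 | step 12 | methyl 6-(ArC–O)-3,5-dioxohexanoate | COC(=O)CC(=O)CC(=O)COc1cc(OC)c(OC)c(OC)c1Oc1cc(OC)c(Oc2cc(OC)cc(OC)c2Oc2cc(OC)c(Oc3cc(OC)c(OC)c(OC)c3)c(OC)c2)c(OC)c1
F8 | step 12 | 2-(ArC–O)benzene-1,3,5-triol | Oc1cc(O)c(Oc2cc(OC)c(OC)c(OC)c2Oc2cc(OC)c(Oc3cc(OC)cc(OC)c3Oc3cc(OC)c(Oc4cc(OC)c(OC)c(OC)c4)c(OC)c3)c(OC)c2)c(O)c1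
F9 | step 12 | 4-[4-(ArC–O)-3,5-dihydroxyphenoxy]-3,5-dimethoxybenzaldehyde | O=Cc1cc(OC)c(Oc2cc(O)c(Oc3cc(OC)c(OC)c(OC)c3Oc3cc(OC)c(Oc4cc(OC)cc(OC)c4Oc4cc(OC)c(Oc5cc(OC)c(OC)c(OC)c5)c(OC)c4)c(OC)c3)c(O)c2)c(OC)c1
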